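In the cedar run, the flask asked about, D stands no higher at 25.0 min than at 3.00 min: 23% against 23%, with a scatter of 2 percentage points. Here G and Q are substrates, L the reagent and D the product.

| setting | cedar | maple | flask |
|---|---|---|---|
| G | 0.050 M | 0.050 M | 0.050 M |
| L | 0.060 M | 0.040 M | 0.0600 M |
| Q | 0.050 M | 0.050 M | 0.0500 M |
| temperature | −20 °C | −25 °C | −20 °C |
| remark | the very flask that is asked about, followed so far | run made earlier |  |
| time |  |  | 40 min |

- cedar (time / min: D / %): 3.00: 23; 6.00: 24; 10.0: 30; 15.0: 24; 20.0: 21; 25.0: 23
- maple (time / min: D / %): 0.167: 4; 0.500: 0; 0.833: 5; 1.33: 0; 2.00: 8; 2.50: 4; 3.00: 8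

(readings scatter by 2 percentage points)

* D, in percent of the G first charged, at 40 min
* the option that brings most further D ("none" if no option brings more than 2 percentage points) (midnight / dawn / winter / summer / none)
* D present, with what was taken out counted in, in percent of the G first charged, after midnight
* D present, with what was taken out counted in, in percent of the G first charged, after summer

- midnight: at 40 min add L, 100% of the amount charged, then wait 80 min
- dawn: at 40 min take out 90% of the D then present, then wait 80 min
- winter: change nothing and wait 80 min more
- summer: at 40 min raise the temperature by 20 K, then wait 80 min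

- D that was removed still counts
- the numbers in the tables scatter by 2 percentage points (one standard deviation)
- additions bring no volume worth counting

The first rung taken here is the making of D. Suppose G + L → D with L held at its charge (pseudo-first-order), and suppose the first cedar reading shows all the G lost so far. G then falls with a rate constant k' = 0.0871 min⁻¹. This gives the making half-life t_m, the time in which L at its charged concentration halves G by forming D, here 7.96 min. As a reading it carries the scatter, and it scales inversely with L. The maple run, colder and with less L, reaches a lower 8% at 3.00 min than cedar's 23%.

The next rung is a contradiction. Since t_m is shorter than the 25.0 min of the run, making alone would carry D to 88.7%, far more than the 23% read. So a flat D is a balance or a lost partner, and a second channel works on a scale close to t_m, taking G or D.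

On the last rung, making fades as G falls while any drain on D continues. My own reckoning therefore puts D at 40 min at or below the cedar mean of 24.2%, and it expects little from more L.

The forecast differs on L. It gives 24% now, midnight as best, 41% after midnight and 25% after summer, reasoning that “A fresh dose of L should then repeat the first burst”.

    D ⇌ E (K = 2.40, k = 8.53 × 10⁻⁴ s⁻¹, Ea = 79.0 kJ mol⁻¹, ΔH = 9.00 kJ mol⁻¹)
    Q + L → Z (k = 0.00326 M⁻¹ s⁻¹, Ea = 55.0 kJ mol⁻¹)
    G + L → D (k = 0.0282 M⁻¹ s⁻¹, Ea = 60.0 kJ mol⁻¹)
    G + Q → X (k = 0.0487 M⁻¹ s⁻¹, Ea = 36.0 kJ mol⁻¹)
    (constants at −20 °C)

The flask gives 16.4% at 40 min. The best option is dawn, with 7.3 points further D, while midnight ends at 13.4% and summer at 10.6%. At 3.06 min D is made 4.70 times faster than it is used up, each step taken net, but at 40.0 min that ratio is 0.143. By then L stands at 51% of its charge, which stretches the t_m reckoned from the cedar reading to 15.6 min, and G stands at 0.63%. In the neighbour flask with 0.24 M of L, t_m shrinks to 1.99 min, and D reads 25.8% with E at 50.1%.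

The data are simulated with constants of no real substance; scatter was added.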